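If coupling partner is charged above the substrate, the bench habit is pseudo-first-order: hold the partner at its charge and let the rest decay exponentially. I began there.

| flask | substrate | coupling partner | free catalyst | remark | time |
|---|---|---|---|---|---|
| violet | 0.62 M | 0.41 M | 120 mM | run made earlier |  |
| grey | 0.62 M | 0.66 M | 120 mM | run made earlier |  |
| Thursday's | 0.62 M | 0.810 M | 120 mM |  | 10 min |
| Tuesday's | 0.62 M | 0.620 M | 120 mM |  | 10 min |

| run | time / min | intermediate / % | substrate / % | target / % |
|---|---|---|---|---|
| violet | 0.667 | 61.8 | 22.3 | 14.3 |
| violet | 2.00 | 48.6 | 16.8 | 32.9 |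
| violet | 3.00 | 42.9 | 15.9 | 41.2 |
| violet | 5.00 | 37.0 | 13.4 | 51.2 |
| violet | 8.00 | 31.0 | 11.5 | 58.6 |
| grey | 0.667 | 56.5 | 22.0 | 22.0 |
| grey | 2.00 | 37.5 | 13.8 | 48.6 |
| grey | 3.00 | 30.7 | 10.2 | 59.3 |
| grey | 5.00 | 20.6 | 7.9 | 71.9 |
| grey | 8.00 | 14.5 | 4.8 | 81.2 |

(scatter of a reading: 0.5 percentage points)

- which of these there is most of at the end, counted by the substrate in it, Thursday's (substrate / intermediate / target)
- which of these there is most of at the end, counted by the substrate in it, Tuesday's (substrate / intermediate / target)
- amount of the one of these that there is most of at the end, in percent of the substrate charged, Thursday's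
- amount of the one of these that there is most of at the end, in percent of the substrate charged, Tuesday's

- a reading or a percentage of target counts all its forms, free or not

I wrote x for the fraction of the substrate charge that had become target and r for partner charge over substrate charge, so that r − x was the partner left on the same scale. Intermediate made up 0.723 of what was not yet target in the grey run at 5.00 min and 0.734 in the violet run, so I took the rate as

dx/dt = κ(1 − x)(r − x),

which integrates to

ln[(r − x) / (r(1 − x))] = κ(r − 1)t, or 1/(1 − x) = 1 + κt where r = 1.

The grey run has r = 1.06, and the change of the left side between its readings at 2.00 min and 8.00 min gave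

κ = 0.457 min⁻¹.

This κ, the fraction turned per minute when what is not yet target and the coupling partner left both stand at unit fraction, was my carried quantity. The violet run read 0.661 for r and 0.493 min⁻¹ for κ, but its last reading leaves r − x at 0.0753 against a scatter of 0.5 percentage points, so I kept grey's.

The habit, x = 1 − exp(−κrt), gave 99.7 % for Thursday's flask. Its border is the ratio of charges: turning over the substrate takes 76.5 % of Thursday's partner charge and 100 % of Tuesday's, so I did not hold the partner at its charge for either flask. The closed form at 10 min gave instead

Thursday's, r = 1.31: x = 92.9 %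

Tuesday's, r = 1.00: x = 82.0 %

So I expected target to hold most of the substrate in both flasks.

The forecast also named target and target, with 92.7 % for Thursday's, where I had 92.9 %, and 82 % for Tuesday's, on the ground that “the rate is first order in partner”.

Thursday's flask gave target at 92.6 %. Tuesday's flask gave target at 81.8 %.

    crystals ⇌ target, rate k1*(cs1 - [target]) while solid is left; crystals form when [target] > cs1 (solubility = 32.0 mM, k = 0.165 s⁻¹)
    free catalyst → spent catalyst (k = 2.11 × 10⁻⁵ s⁻¹)
    coupling partner + free catalyst + intermediate → free catalyst + target (k = 0.139 L² mol⁻² s⁻¹)
    substrate + free catalyst ⇌ free catalyst + intermediate (K = 2.78, k = 1.41 L mol⁻¹ s⁻¹)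

Read backwards, Tuesday's result puts κ at 0.449 min⁻¹. I then put the carried 0.457 min⁻¹ on the neighbouring flask, the same charges as Tuesday's read at 4.0 min. With r still 1.00, the same line gives x = 64.6 %. That flask held target at 64.0 %, below the reckoning, with intermediate at 26.4 % and substrate at 9.65 %.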